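**Strategy.** The route rests on disconnecting the C2–C3 bond of ring C (the pyranone: O1, C2, C3, C4, C4a, C8a). C2, the methylene on the ring oxygen O1, is traced back to the methyl group of an aryl methyl ether. C3, flanked by the C4 ketone and ring B, is traced back to a diazo carbon. The key step is an enantioselective dirhodium-carbene insertion into a methoxy C–H bond that closes ring C, forms C2–C3 and sets the C3 stereocentre in one operation. Its precursor is an open-chain 2-diazo-1,2-diarylethanone, made by α-arylation of a prenylated acetophenone with a prenylated aryl bromide and then diazo transfer; all phenols except the methoxy are silylated.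

Key step: step 8

Remark: the sense of induction of the chiral dirhodium catalyst with this substrate cannot be predicted with certainty; a first run would show which enantiomer of Rh2(PTAD)4 gives the (3S) series.

**Step 1**
Reactants: 1 1-(4-hydroxy-2-methoxyphenyl)ethanone
Product: 2 1-(5-bromo-4-hydroxy-2-methoxyphenyl)ethanone
Conditions: NBS (1.0 equiv), MeCN, 0 °C
Reagents that add atoms: N-bromosuccinimide, O=C1CCC(=O)N1Br
Why: Electrophilic aromatic bromination, in which the free 4-hydroxyl (ortho) and the 2-methoxy group (para) both direct to C5 while C3 between the two oxygens is shielded, so the 5-bromide should form without attack on the acetyl group.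

**Step 2**
Reactants: 2 1-(5-bromo-4-hydroxy-2-methoxyphenyl)ethanone
Product: 3 1-[5-bromo-4-(tert-butyldimethylsilyloxy)-2-methoxyphenyl]ethanone
Conditions: TBSCl, imidazole, DMF, rt
Reagents that add atoms: tert-butyldimethylsilyl chloride, CC(C)(C)[Si](C)(C)Cl
Why: Imidazole-promoted silylation of a phenol, which masks the acidic O–H for the later enolate, diazo and carbene chemistry.

**Step 3**
Reactants: 3 1-[5-bromo-4-(tert-butyldimethylsilyloxy)-2-methoxyphenyl]ethanone; 4 tributyl(3-methylbut-2-enyl)stannane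
Product: 5 1-[4-(tert-butyldimethylsilyloxy)-2-methoxy-5-(3-methylbut-2-enyl)phenyl]ethanone (fragment A)
Conditions: Pd(PPh3)4 (5 mol %), DMF, 90 °C
Reagents that add atoms: none
Why: Stille cross-coupling, in which zerovalent palladium inserts into the aryl bromide and reductive elimination at the unhindered primary allyl terminus should give the linear prenyl arene under neutral conditions that spare the ketone and the silyl ether.

**Step 4**
Reactants: 6 4,6-dibromobenzene-1,3-diol
Product: 7 1,5-dibromo-2,4-bis(tert-butyldimethylsilyloxy)benzene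
Conditions: TBSCl (2.4 equiv), imidazole, DMF, rt
Reagents that add atoms: tert-butyldimethylsilyl chloride, CC(C)(C)[Si](C)(C)Cl
Why: Double silylation of the resorcinol; silicon on the future 2'-oxygen matters because it offers the later carbene no C–H on the atom bonded to that oxygen.

**Step 5**
Reactants: 7 1,5-dibromo-2,4-bis(tert-butyldimethylsilyloxy)benzene; 8 1-bromo-3-methylbut-2-ene (prenyl bromide)
Product: 10 1-bromo-2,4-bis(tert-butyldimethylsilyloxy)-5-(3-methylbut-2-enyl)benzene (fragment B), via arylmagnesium chloride 9 (not isolated)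
Conditions: i-PrMgCl·LiCl (1.05 equiv), THF, 0 °C → rt; then Li2CuCl4 (3 mol %), 8, 0 °C
Reagents that add atoms: none
Why: Bromine–magnesium exchange should stop after one bromine because the electron-rich arylmagnesium species resists a second exchange, and the copper-catalysed Grignard–allyl halide coupling takes place at the primary carbon of 8; the two bromines of 7 are equivalent, so one regioisomer results.

**Step 6**
Reactants: 5 1-[4-(tert-butyldimethylsilyloxy)-2-methoxy-5-(3-methylbut-2-enyl)phenyl]ethanone; 10 1-bromo-2,4-bis(tert-butyldimethylsilyloxy)-5-(3-methylbut-2-enyl)benzene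
Product: 11 2-[2,4-bis(tert-butyldimethylsilyloxy)-5-(3-methylbut-2-enyl)phenyl]-1-[4-(tert-butyldimethylsilyloxy)-2-methoxy-5-(3-methylbut-2-enyl)phenyl]ethanone
Conditions: Pd(OAc)2 (2 mol %), MePhos (2-dicyclohexylphosphino-2'-methylbiphenyl, 4 mol %), K3PO4, toluene, 80 °C
Reagents that add atoms: none
Why: Palladium-catalysed α-arylation of a methyl ketone, in which the weak, insoluble base K3PO4 should spare the aryl silyl ethers and the more acidic product is held as its enolate, which prevents a second arylation.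

**Step 7**
Reactants: 11 the deoxybenzoin from step 6
Product: 12 2-[2,4-bis(tert-butyldimethylsilyloxy)-5-(3-methylbut-2-enyl)phenyl]-1-[4-(tert-butyldimethylsilyloxy)-2-methoxy-5-(3-methylbut-2-enyl)phenyl]-2-diazoethanone
Conditions: p-ABSA, DBU, anhydrous MeCN, 0 °C → rt
Reagents that add atoms: 4-acetamidobenzenesulfonyl azide (p-ABSA), CC(=O)Nc1ccc(cc1)S(=O)(=O)N=[N+]=[N-]
Why: Regitz diazo transfer to the doubly activated methylene between the ketone and ring B, which is acidic enough for DBU and gives the donor/acceptor diazo ketone.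

**Step 8**
Reactants: 12 the diazo ketone from step 7
Product: 14 (3S)-7-(tert-butyldimethylsilyloxy)-3-[2,4-bis(tert-butyldimethylsilyloxy)-5-(3-methylbut-2-enyl)phenyl]-6-(3-methylbut-2-enyl)chroman-4-one, via rhodium carbene 13 (not isolated)
Conditions: Rh2(PTAD)4 (1 mol %, the enantiomer that gives (3S)-14), PhCF3, 0 °C, slow addition of 12, 4 Å MS
Reagents that add atoms: none
Why: The divalent rhodium catalyst Rh2(PTAD)4 expels dinitrogen from 12 to give the electrophilic donor/acceptor carbene 13 (ring B as donor, the ketone as acceptor), which inserts into a C–H bond of the neighbouring methoxy group through a three-centre, hydride-transfer-like transition state stabilised by the oxygen lone pair, so that the C2–C3 and C3–H bonds form together. The closest known reaction types are the dirhodium-catalysed intramolecular C–H insertion of 2-alkoxyphenyl α-diazo ketones to chroman-4-ones and the enantioselective insertion of aryl-substituted rhodium carbenes into methyl ethers. Ring C closes as a six-membered ring by 1,6-insertion (carbene carbon C3, then C4, C4a, C8a, O1 and the methyl carbon as C2). The C3 stereocentre is set under catalyst control, because the chiral carboxylate ligands leave one face of the carbene open to the approaching C–H bond, and the catalyst antipode is chosen for (S). The step needs chemoselectivity for the methoxy C–H: the 2'-oxygen carries silicon, so the otherwise favoured 1,5-insertion has no C–H to use; the prenyl alkenes sit meta to the side chain and cannot reach the carbene within the molecule; slow addition at high dilution suppresses bimolecular cyclopropanation and carbene dimerisation; and reversible oxonium ylide formation at the methoxy oxygen has no easy exit because methyl migrates poorly. The neutral, aprotic medium should leave the enolisable C3–H of 14 untouched.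

**Step 9**
Reactants: 14 the tris-silylated (3S)-isoflavanone from step 8
Product: 15 (3S)-3-[2,4-dihydroxy-5-(3-methylbut-2-enyl)phenyl]-7-hydroxy-6-(3-methylbut-2-enyl)chroman-4-one (CNP0166009.1)
Conditions: TBAF/AcOH (1:1, 3.5 equiv), THF, 0 °C
Reagents that add atoms: none
Why: Fluoride-mediated cleavage of aryl silyl ethers, buffered with acetic acid so that neither phenoxide nor enolate builds up, which should preserve both the C3 stereocentre next to the ketone and the acid-sensitive ortho-prenyl phenols.

**Compound list**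
1 | 1-(4-hydroxy-2-methoxyphenyl)ethanone | CC(=O)c1ccc(O)cc1OC | starting material
2 | 1-(5-bromo-4-hydroxy-2-methoxyphenyl)ethanone | CC(=O)c1cc(Br)c(O)cc1OC | intermediate
3 | 1-[5-bromo-4-(tert-butyldimethylsilyloxy)-2-methoxyphenyl]ethanone | CC(=O)c1cc(Br)c(O[Si](C)(C)C(C)(C)C)cc1OC | intermediate
4 | tributyl(3-methylbut-2-enyl)stannane | CCCC[Sn](CCCC)(CCCC)CC=C(C)C | starting material
5 | 1-[4-(tert-butyldimethylsilyloxy)-2-methoxy-5-(3-methylbut-2-enyl)phenyl]ethanone | CC(=O)c1cc(CC=C(C)C)c(O[Si](C)(C)C(C)(C)C)cc1OC | intermediate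
6 | 4,6-dibromobenzene-1,3-diol | Oc1cc(O)c(Br)cc1Br | starting material
7 | 1,5-dibromo-2,4-bis(tert-butyldimethylsilyloxy)benzene | CC(C)(C)[Si](C)(C)Oc1cc(O[Si](C)(C)C(C)(C)C)c(Br)cc1Br | intermediate
8 | 1-bromo-3-methylbut-2-ene | CC(C)=CCBr | starting material
9 | [5-bromo-2,4-bis(tert-butyldimethylsilyloxy)phenyl]magnesium chloride | CC(C)(C)[Si](C)(C)Oc1cc(O[Si](C)(C)C(C)(C)C)c([Mg]Cl)cc1Br | intermediate
10 | 1-bromo-2,4-bis(tert-butyldimethylsilyloxy)-5-(3-methylbut-2-enyl)benzene | CC(C)=CCc1cc(Br)c(O[Si](C)(C)C(C)(C)C)cc1O[Si](C)(C)C(C)(C)C | intermediate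
11 | 2-[2,4-bis(tert-butyldimethylsilyloxy)-5-(3-methylbut-2-enyl)phenyl]-1-[4-(tert-butyldimethylsilyloxy)-2-methoxy-5-(3-methylbut-2-enyl)phenyl]ethanone | COc1cc(O[Si](C)(C)C(C)(C)C)c(CC=C(C)C)cc1C(=O)Cc1cc(CC=C(C)C)c(O[Si](C)(C)C(C)(C)C)cc1O[Si](C)(C)C(C)(C)C | intermediate
12 | 2-diazo derivative of 11 at the methylene carbon | COc1cc(O[Si](C)(C)C(C)(C)C)c(CC=C(C)C)cc1C(=O)C(=[N+]=[N-])c1cc(CC=C(C)C)c(O[Si](C)(C)C(C)(C)C)cc1O[Si](C)(C)C(C)(C)C | intermediate
13 | rhodium carbene derived from 12 (Rh stands for the Rh2(PTAD)4 unit) | COc1cc(O[Si](C)(C)C(C)(C)C)c(CC=C(C)C)cc1C(=O)C(=[Rh])c1cc(CC=C(C)C)c(O[Si](C)(C)C(C)(C)C)cc1O[Si](C)(C)C(C)(C)C | intermediate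
14 | (3S)-7-(tert-butyldimethylsilyloxy)-3-[2,4-bis(tert-butyldimethylsilyloxy)-5-(3-methylbut-2-enyl)phenyl]-6-(3-methylbut-2-enyl)chroman-4-one | CC(C)=CCc1cc2c(cc1O[Si](C)(C)C(C)(C)C)OC[C@H](c1cc(CC=C(C)C)c(O[Si](C)(C)C(C)(C)C)cc1O[Si](C)(C)C(C)(C)C)C2=O | intermediate
15 | (3S)-3-[2,4-dihydroxy-5-(3-methylbut-2-enyl)phenyl]-7-hydroxy-6-(3-methylbut-2-enyl)chroman-4-one | CC(C)=CCc1cc2c(cc1O)OC[C@H](c1cc(CC=C(C)C)c(O)cc1O)C2=O | target

**Step count.** Total: 9 steps. Longest linear sequence: 7 steps (steps 1, 2, 3, 6, 7, 8, 9).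

**Steps most likely to fail**

Step 8. The carbene may be diverted, by oxonium ylide formation at the methoxy oxygen followed by methyl shift or by insertion into a silicon-bound methyl group, or the insertion may proceed with poor facial selectivity. The fallback sets out from 11 and comes back at 14. Chelation-assisted cleavage of the methoxy group ortho to the ketone (MgI2·OEt2, toluene, 60 °C) should give 2-[2,4-bis(tert-butyldimethylsilyloxy)-5-(3-methylbut-2-enyl)phenyl]-1-[4-(tert-butyldimethylsilyloxy)-2-hydroxy-5-(3-methylbut-2-enyl)phenyl]ethanone F1. Heating with N,N-dimethylformamide dimethyl acetal (toluene, 90 °C) should give, through the enaminone, the isoflavone 7-(tert-butyldimethylsilyloxy)-3-[2,4-bis(tert-butyldimethylsilyloxy)-5-(3-methylbut-2-enyl)phenyl]-6-(3-methylbut-2-enyl)chromen-4-one F2. Asymmetric transfer hydrogenation (RuCl[(S,S)-TsDPEN](p-cymene), HCO2H/Et3N, EtOAc; antipode chosen for 4S) reduces the C2=C3 bond and then the ketone with dynamic kinetic resolution at C3, and should give the cis alcohol (3S,4S)-7-(tert-butyldimethylsilyloxy)-3-[2,4-bis(tert-butyldimethylsilyloxy)-5-(3-methylbut-2-enyl)phenyl]-6-(3-methylbut-2-enyl)chroman-4-ol F3. Dess–Martin oxidation (NaHCO3, CH2Cl2, 0 °C) then returns the ketone without touching C3 and gives 14.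

Step 6. Oxidative addition into the electron-rich bromide next to a bulky silyl ether may be slow, and the base may strip aryl silyl ethers or cause a second arylation. The fallback reverses the polarity of the coupling; it sets out from 5 and 10 and comes back at 11. Ketone 5 is converted (TMSOTf, Et3N, CH2Cl2, 0 °C) into its enol ether tert-butyldimethyl{2-(3-methylbut-2-enyl)-5-methoxy-4-[1-(trimethylsilyloxy)vinyl]phenoxy}silane F4. NBS (THF, −78 °C) should attack the enol ether far faster than the prenyl alkene and give 2-bromo-1-[4-(tert-butyldimethylsilyloxy)-2-methoxy-5-(3-methylbut-2-enyl)phenyl]ethanone F5. Bromide 10 is borylated (B2pin2, PdCl2(dppf), KOAc, dioxane, 80 °C) to 2-[2,4-bis(tert-butyldimethylsilyloxy)-5-(3-methylbut-2-enyl)phenyl]-4,4,5,5-tetramethyl-1,3,2-dioxaborolane F6. Suzuki–Miyaura coupling of F5 with F6 (Pd(OAc)2, tri(1-naphthyl)phosphine, K3PO4, THF with a trace of water, rt) gives 11.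

Step 3. Transfer of the allyl group from tin to palladium with allylic transposition would give the branched 1,1-dimethylallyl isomer, and oxidative addition next to the silyl ether may be sluggish. The fallback makes the aryl–CH2 bond by direct displacement at the primary carbon of prenyl bromide; it sets out from 3 and comes back at 5. The ketone is masked (1,2-bis(trimethylsilyloxy)ethane, cat. TMSOTf, CH2Cl2, −78 °C) as 2-[5-bromo-4-(tert-butyldimethylsilyloxy)-2-methoxyphenyl]-2-methyl-1,3-dioxolane F7. Bromine–lithium exchange (n-BuLi, THF, −78 °C, kept cold to avoid silyl migration) and alkylation with 8 in the presence of Li2CuCl4 should give 2-[4-(tert-butyldimethylsilyloxy)-2-methoxy-5-(3-methylbut-2-enyl)phenyl]-2-methyl-1,3-dioxolane F8. Mild hydrolysis (PPTS, acetone/water, rt) returns 5.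

**Further compounds**
F1 | step 8 | 2-[2,4-bis(tert-butyldimethylsilyloxy)-5-(3-methylbut-2-enyl)phenyl]-1-[4-(tert-butyldimethylsilyloxy)-2-hydroxy-5-(3-methylbut-2-enyl)phenyl]ethanone | Oc1cc(O[Si](C)(C)C(C)(C)C)c(CC=C(C)C)cc1C(=O)Cc1cc(CC=C(C)C)c(O[Si](C)(C)C(C)(C)C)cc1O[Si](C)(C)C(C)(C)C
F2 | step 8 | 7-(tert-butyldimethylsilyloxy)-3-[2,4-bis(tert-butyldimethylsilyloxy)-5-(3-methylbut-2-enyl)phenyl]-6-(3-methylbut-2-enyl)chromen-4-one | CC(C)=CCc1cc2c(cc1O[Si](C)(C)C(C)(C)C)OC=C(c1cc(CC=C(C)C)c(O[Si](C)(C)C(C)(C)C)cc1O[Si](C)(C)C(C)(C)C)C2=O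
F3 | step 8 | (3S,4S)-7-(tert-butyldimethylsilyloxy)-3-[2,4-bis(tert-butyldimethylsilyloxy)-5-(3-methylbut-2-enyl)phenyl]-6-(3-methylbut-2-enyl)chroman-4-ol | CC(C)=CCc1cc2c(cc1O[Si](C)(C)C(C)(C)C)OC[C@H](c1cc(CC=C(C)C)c(O[Si](C)(C)C(C)(C)C)cc1O[Si](C)(C)C(C)(C)C)[C@@H]2O
F4 | step 6 | tert-butyldimethyl{2-(3-methylbut-2-enyl)-5-methoxy-4-[1-(trimethylsilyloxy)vinyl]phenoxy}silane | C=C(O[Si](C)(C)C)c1cc(CC=C(C)C)c(O[Si](C)(C)C(C)(C)C)cc1OC
F5 | step 6 | 2-bromo-1-[4-(tert-butyldimethylsilyloxy)-2-methoxy-5-(3-methylbut-2-enyl)phenyl]ethanone | BrCC(=O)c1cc(CC=C(C)C)c(O[Si](C)(C)C(C)(C)C)cc1OC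
F6 | step 6 | 2-[2,4-bis(tert-butyldimethylsilyloxy)-5-(3-methylbut-2-enyl)phenyl]-4,4,5,5-tetramethyl-1,3,2-dioxaborolane | CC(C)=CCc1cc(B2OC(C)(C)C(C)(C)O2)c(O[Si](C)(C)C(C)(C)C)cc1O[Si](C)(C)C(C)(C)C
F7 | step 3 | 2-[5-bromo-4-(tert-butyldimethylsilyloxy)-2-methoxyphenyl]-2-methyl-1,3-dioxolane | COc1cc(O[Si](C)(C)C(C)(C)C)c(Br)cc1C1(C)OCCO1
F8 | step 3 | 2-[4-(tert-butyldimethylsilyloxy)-2-methoxy-5-(3-methylbut-2-enyl)phenyl]-2-methyl-1,3-dioxolane | COc1cc(O[Si](C)(C)C(C)(C)C)c(CC=C(C)C)cc1C1(C)OCCO1
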